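**Retrosynthetic overview**
1. Target 36 comes from allyl ester 35 by deallylation; the C2 ketone comes from the silyl ether in cycloadduct 33 (desilylation, oxidation).
2. Ring A (cyclohexene) and ring B (cyclopentane) close together in one intramolecular Diels-Alder reaction of the linear (E,E,E)-triene/(E)-enoate 32, which sets C3a, C4, C5 and C7a.
3. 32 comes from aldehyde 31 and ylide 8; the styryl triene is built from aldehyde 20 by two Wittig homologations with ylide 3 and one Horner-Wadsworth-Emmons reaction.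
4. The Me/OSi/Et triad of 20 comes from Fráter-Seebach ethylation of β-hydroxy ester 15, made by ketoreductase reduction of β-keto ester 14 (Claisen product of silylated ester 11).
5. The first stereocentre (C3 of the target) is set by rhodium-catalysed asymmetric hydrogenation of achiral acrylate 9.

Assumption: in step 3 the (R,R) antipode of the ligand is taken as the one that gives the (S)-ester; if a trial run shows the opposite sense, the (S,S) ligand is used and nothing else changes.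

Ring positions use indene numbering (C4 carries the carboxyl group).

**Route**

Step 1
Reactants: 1 ethyl 2-(triphenylphosphoranylidene)acetate
Product: 3 ethyl 2-(triphenylphosphoranylidene)butanoate, via phosphonium iodide 2 (not isolated)
Conditions: EtI (5 equiv), CHCl3, 60 °C; concentrate; then aq NaOH, CH2Cl2, 0 °C
Reagents that add atoms: ethyl iodide, CCI
Why: C-alkylation of the ester-stabilised ylide by the primary iodide gives the α-ethyl phosphonium salt (excess iodide carries the alkylation to completion despite transylidation), and cold hydroxide deprotonates it to the α-substituted stabilised ylide.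

Step 2
Reactants: 4 propyltriphenylphosphonium bromide; 5 allyl chloroformate
Product: 8 prop-2-en-1-yl 2-(triphenylphosphoranylidene)butanoate, via triphenyl(propylidene)phosphorane 6 (not isolated), via acylphosphonium chloride 7 (not isolated)
Conditions: 4 (2.0 equiv), NaN(SiMe3)2 (2.0 equiv), THF, 0 °C; then 5 (1.0 equiv), -78 °C to rt
Reagents that add atoms: none
Why: C-acylation of the non-stabilised ylide by the chloroformate followed by transylidation (a second equivalent of 6 deprotonates 7) is the standard Bestmann route to α-alkyl ester-stabilised ylides, and the allyl ester can later be removed without hydrolysis.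

Step 3
Reactants: 9 methyl 2-(hydroxymethyl)acrylate
Product: 10 methyl (S)-3-hydroxy-2-methylpropanoate
Conditions: [Rh(cod)2]BF4 (0.5 mol%), (R,R)-Me-DuPhos (0.55 mol%), H2 (5 bar), MeOH, 25 °C
Reagents that add atoms: none
Why: Catalytic asymmetric hydrogenation of the hydroxyl/ester-chelated 1,1-disubstituted alkene by the cationic rhodium bisphospholane complex sets the first stereocentre (later C3) by enantioface selection.

Step 4
Reactants: 10 methyl (S)-3-hydroxy-2-methylpropanoate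
Product: 11 methyl (S)-3-((tert-butyldimethylsilyl)oxy)-2-methylpropanoate
Conditions: TBSCl, imidazole, CH2Cl2, 0 °C to rt
Reagents that add atoms: tert-butyldimethylsilyl chloride (TBSCl), CC(C)(C)[Si](C)(C)Cl
Why: Imidazole-mediated silylation of the primary alcohol is non-basic enough to leave the α-stereocentre untouched.

Step 5
Reactants: 11 methyl (S)-3-((tert-butyldimethylsilyl)oxy)-2-methylpropanoate; 12 tert-butyl acetate
Product: 14 tert-butyl (S)-5-((tert-butyldimethylsilyl)oxy)-4-methyl-3-oxopentanoate, via lithium enolate of tert-butyl acetate 13 (not isolated)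
Conditions: LiN(i-Pr)2 (3.0 equiv), 12 (3.0 equiv), THF, -78 °C; then 11, -78 to -40 °C; aq NH4Cl
Reagents that add atoms: none
Why: Crossed Claisen condensation at low temperature; the product is stored as its C2 enolate until quench, which shields the C4 stereocentre from epimerisation.

Step 6
Reactants: 14 tert-butyl (S)-5-((tert-butyldimethylsilyl)oxy)-4-methyl-3-oxopentanoate
Product: 15 tert-butyl (3S,4S)-5-((tert-butyldimethylsilyl)oxy)-3-hydroxy-4-methylpentanoate
Conditions: ketoreductase ((3S)-selective, NADPH-dependent, chosen from a commercial panel), NADP+ (cat.), i-PrOH (15% v/v), phosphate buffer pH 7, 30 °C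
Reagents that add atoms: none
Why: Enzymatic carbonyl reduction of a β-keto ester with isopropanol-coupled cofactor recycling; the enzyme delivers hydride to the ketone face that gives the (3S) carbinol (3,4-syn) under catalyst control at neutral pH.

Step 7
Reactants: 15 tert-butyl (3S,4S)-5-((tert-butyldimethylsilyl)oxy)-3-hydroxy-4-methylpentanoate
Product: 17 tert-butyl (2R,3R,4S)-5-((tert-butyldimethylsilyl)oxy)-2-ethyl-3-hydroxy-4-methylpentanoate, via dilithium alkoxide enolate 16 (not isolated)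
Conditions: LiN(i-Pr)2 (2.3 equiv), THF, -78 to -20 °C; then EtI (4 equiv), DMPU, -78 to 0 °C; aq NH4Cl
Reagents that add atoms: ethyl iodide, CCI
Why: Fráter-Seebach alkylation: the lithium-chelated alkoxide enolate is ethylated anti to the C3 oxygen, which sets the ethyl-bearing centre (later C1) 1,3-anti to the methyl centre.

Step 8
Reactants: 17 tert-butyl (2R,3R,4S)-5-((tert-butyldimethylsilyl)oxy)-2-ethyl-3-hydroxy-4-methylpentanoate
Product: 18 tert-butyl (2R,3R,4S)-3,5-bis((tert-butyldimethylsilyl)oxy)-2-ethyl-4-methylpentanoate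
Conditions: TBSOTf, 2,6-lutidine, CH2Cl2, -78 to 0 °C
Reagents that add atoms: tert-butyldimethylsilyl trifluoromethanesulfonate (TBSOTf), CC(C)(C)[Si](C)(C)OS(=O)(=O)C(F)(F)F
Why: Silyl triflate silylation caps the hindered secondary alcohol without retro-aldol or epimerisation, and the tert-butyl ester survives at low temperature.

Step 9
Reactants: 18 tert-butyl (2R,3R,4S)-3,5-bis((tert-butyldimethylsilyl)oxy)-2-ethyl-4-methylpentanoate
Product: 19 (2S,3R,4S)-3,5-bis((tert-butyldimethylsilyl)oxy)-2-ethyl-4-methylpentan-1-ol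
Conditions: LiAlH4, Et2O, 0 °C; then H2O, aq NaOH
Reagents that add atoms: none
Why: Hydride reduction of the hindered ester to the primary alcohol leaves both silyl ethers and all stereocentres intact.

Step 10
Reactants: 19 (2S,3R,4S)-3,5-bis((tert-butyldimethylsilyl)oxy)-2-ethyl-4-methylpentan-1-ol
Product: 20 (2R,3R,4S)-3,5-bis((tert-butyldimethylsilyl)oxy)-2-ethyl-4-methylpentanal
Conditions: Dess-Martin periodinane, NaHCO3, CH2Cl2, 0 °C to rt; used crude
Reagents that add atoms: none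
Why: Buffered Dess-Martin oxidation gives the α-branched aldehyde under near-neutral conditions that do not epimerise it or eliminate the β-silyloxy group.

Step 11
Reactants: 20 (2R,3R,4S)-3,5-bis((tert-butyldimethylsilyl)oxy)-2-ethyl-4-methylpentanal; 3 ethyl 2-(triphenylphosphoranylidene)butanoate
Product: 21 ethyl (2E,4S,5S,6S)-5,7-bis((tert-butyldimethylsilyl)oxy)-2,4-diethyl-6-methylhept-2-enoate
Conditions: toluene, 100 °C
Reagents that add atoms: none
Why: Wittig olefination with a stabilised, α-substituted ylide is neutral (no epimerisation) and gives the (E)-trisubstituted enoate under thermodynamic control.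

Step 12
Reactants: 21 ethyl (2E,4S,5S,6S)-5,7-bis((tert-butyldimethylsilyl)oxy)-2,4-diethyl-6-methylhept-2-enoate
Product: 22 (2E,4S,5S,6S)-5,7-bis((tert-butyldimethylsilyl)oxy)-2,4-diethyl-6-methylhept-2-en-1-ol
Conditions: i-Bu2AlH (2.5 equiv), CH2Cl2, -78 °C; aq KNaC4H4O6
Reagents that add atoms: none
Why: 1,2-Reduction of the enoate by the aluminium hydride gives the allylic alcohol without touching the alkene geometry.

Step 13
Reactants: 22 (2E,4S,5S,6S)-5,7-bis((tert-butyldimethylsilyl)oxy)-2,4-diethyl-6-methylhept-2-en-1-ol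
Product: 23 (2E,4S,5S,6S)-5,7-bis((tert-butyldimethylsilyl)oxy)-2,4-diethyl-6-methylhept-2-enal
Conditions: MnO2, CH2Cl2, rt
Reagents that add atoms: none
Why: Chemoselective allylic oxidation on the manganese dioxide surface gives the (E)-enal under neutral conditions.

Step 14
Reactants: 23 (2E,4S,5S,6S)-5,7-bis((tert-butyldimethylsilyl)oxy)-2,4-diethyl-6-methylhept-2-enal; 3 ethyl 2-(triphenylphosphoranylidene)butanoate
Product: 24 ethyl (2E,4E,6S,7S,8S)-7,9-bis((tert-butyldimethylsilyl)oxy)-2,4,6-triethyl-8-methylnona-2,4-dienoate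
Conditions: toluene, 110 °C
Reagents that add atoms: none
Why: A second stabilised-ylide Wittig olefination extends the chain to the (E,E)-dienoate with the same reliable (E) selectivity.

Step 15
Reactants: 24 ethyl (2E,4E,6S,7S,8S)-7,9-bis((tert-butyldimethylsilyl)oxy)-2,4,6-triethyl-8-methylnona-2,4-dienoate
Product: 25 (2E,4E,6S,7S,8S)-7,9-bis((tert-butyldimethylsilyl)oxy)-2,4,6-triethyl-8-methylnona-2,4-dien-1-ol
Conditions: i-Bu2AlH (2.5 equiv), CH2Cl2, -78 °C; aq KNaC4H4O6
Reagents that add atoms: none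
Why: 1,2-Reduction of the dienoate to the dienol, as in step 12.

Step 16
Reactants: 25 (2E,4E,6S,7S,8S)-7,9-bis((tert-butyldimethylsilyl)oxy)-2,4,6-triethyl-8-methylnona-2,4-dien-1-ol
Product: 26 (2E,4E,6S,7S,8S)-7,9-bis((tert-butyldimethylsilyl)oxy)-2,4,6-triethyl-8-methylnona-2,4-dienal
Conditions: MnO2, CH2Cl2, rt
Reagents that add atoms: none
Why: Allylic oxidation with manganese dioxide, as in step 13, gives the dienal without isomerisation.

Step 17
Reactants: 26 (2E,4E,6S,7S,8S)-7,9-bis((tert-butyldimethylsilyl)oxy)-2,4,6-triethyl-8-methylnona-2,4-dienal; 27 diethyl benzylphosphonate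
Product: 29 ((1E,3E,5E,7S,8S,9S)-8,10-bis((tert-butyldimethylsilyl)oxy)-3,5,7-triethyl-9-methyldeca-1,3,5-trien-1-yl)benzene, via sodium phosphonate carbanion 28 (not isolated)
Conditions: 27, NaH, THF, 0 °C; then 26, -78 °C to rt
Reagents that add atoms: none
Why: Horner-Wadsworth-Emmons olefination with the aryl-stabilised phosphonate anion gives the (E)-styryl alkene; adding the aldehyde cold to the preformed anion favours carbonyl addition over vinylogous deprotonation.

Step 18
Reactants: 29 ((1E,3E,5E,7S,8S,9S)-8,10-bis((tert-butyldimethylsilyl)oxy)-3,5,7-triethyl-9-methyldeca-1,3,5-trien-1-yl)benzene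
Product: 30 (2S,3S,4S,5E,7E,9E)-3-((tert-butyldimethylsilyl)oxy)-4,6,8-triethyl-2-methyl-10-phenyldeca-5,7,9-trien-1-ol
Conditions: HF·pyridine, pyridine, THF, 0 °C
Reagents that add atoms: none
Why: Buffered fluoride desilylation removes the unhindered primary silyl ether much faster than the secondary one flanked by two branched carbons.

Step 19
Reactants: 30 (2S,3S,4S,5E,7E,9E)-3-((tert-butyldimethylsilyl)oxy)-4,6,8-triethyl-2-methyl-10-phenyldeca-5,7,9-trien-1-ol
Product: 31 (2R,3S,4S,5E,7E,9E)-3-((tert-butyldimethylsilyl)oxy)-4,6,8-triethyl-2-methyl-10-phenyldeca-5,7,9-trienal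
Conditions: Dess-Martin periodinane, NaHCO3, CH2Cl2, 0 °C; used crude
Reagents that add atoms: none
Why: Buffered Dess-Martin oxidation gives the α-methyl aldehyde without epimerisation (the descriptor changes from S to R only because the priorities change).

Step 20
Reactants: 31 (2R,3S,4S,5E,7E,9E)-3-((tert-butyldimethylsilyl)oxy)-4,6,8-triethyl-2-methyl-10-phenyldeca-5,7,9-trienal; 8 prop-2-en-1-yl 2-(triphenylphosphoranylidene)butanoate
Product: 33 prop-2-en-1-yl (1S,2R,3S,3aR,4R,5S,7aR)-2-((tert-butyldimethylsilyl)oxy)-1,4,5,7-tetraethyl-3-methyl-5-((E)-2-phenylethenyl)-2,3,3a,4,5,7a-hexahydro-1H-indene-4-carboxylate, via tetraene allyl ester 32 (not isolated)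
Conditions: toluene, 90 °C; then 110 °C, BHT (cat.)
Reagents that add atoms: none
Why: Wittig olefination gives the (E)-enoate, which undergoes an intramolecular Diels-Alder reaction with the (E,E)-diene through the ester-endo, trans-fused transition state. Both allylic stereocentres place their hydrogen in the plane of the neighbouring ethyl-bearing alkene (A(1,3) strain), so C3a, C4, C5 and C7a are set in one matched event.

Step 21
Reactants: 33 prop-2-en-1-yl (1S,2R,3S,3aR,4R,5S,7aR)-2-((tert-butyldimethylsilyl)oxy)-1,4,5,7-tetraethyl-3-methyl-5-((E)-2-phenylethenyl)-2,3,3a,4,5,7a-hexahydro-1H-indene-4-carboxylate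
Product: 34 prop-2-en-1-yl (1S,2R,3S,3aR,4R,5S,7aR)-1,4,5,7-tetraethyl-2-hydroxy-3-methyl-5-((E)-2-phenylethenyl)-2,3,3a,4,5,7a-hexahydro-1H-indene-4-carboxylate
Conditions: aq HF (48%), MeCN, rt
Reagents that add atoms: none
Why: Fluoride-driven desilylation of the hindered secondary silyl ether; the carboxyl is still an ester, so acid-induced lactonisation onto the alkenes cannot occur.

Step 22
Reactants: 34 prop-2-en-1-yl (1S,2R,3S,3aR,4R,5S,7aR)-1,4,5,7-tetraethyl-2-hydroxy-3-methyl-5-((E)-2-phenylethenyl)-2,3,3a,4,5,7a-hexahydro-1H-indene-4-carboxylate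
Product: 35 prop-2-en-1-yl (1S,3S,3aR,4R,5S,7aR)-1,4,5,7-tetraethyl-3-methyl-2-oxo-5-((E)-2-phenylethenyl)-2,3,3a,4,5,7a-hexahydro-1H-indene-4-carboxylate
Conditions: Dess-Martin periodinane, NaHCO3, CH2Cl2, rt
Reagents that add atoms: none
Why: Dess-Martin oxidation gives the cyclopentanone; both α-centres already carry their substituents trans to the ring-fusion bonds (the stable arrangement), so they are not scrambled.

Step 23
Reactants: 35 prop-2-en-1-yl (1S,3S,3aR,4R,5S,7aR)-1,4,5,7-tetraethyl-3-methyl-2-oxo-5-((E)-2-phenylethenyl)-2,3,3a,4,5,7a-hexahydro-1H-indene-4-carboxylate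
Product: 36 (1S,3S,3aR,4R,5S,7aR)-1,4,5,7-tetraethyl-3-methyl-2-oxo-5-((E)-2-phenylethenyl)-2,3,3a,4,5,7a-hexahydro-1H-indene-4-carboxylic acid
Conditions: Pd(PPh3)4 (5 mol%), morpholine, THF, rt; then aq citric acid
Reagents that add atoms: none
Why: Tsuji-Trost deallylation: zerovalent palladium ionises the allyl ester at the unhindered allyl carbon and morpholine traps the π-allyl, so the neopentyl quaternary carboxyl is freed without hydrolysis or base-induced epimerisation.

**Compound list**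
1 | ethyl 2-(triphenylphosphoranylidene)acetate | CCOC(=O)C=P(c1ccccc1)(c1ccccc1)c1ccccc1 | starting material
2 | (1-ethoxy-1-oxobutan-2-yl)triphenylphosphonium iodide (racemic) | CCOC(=O)C(CC)[P+](c1ccccc1)(c1ccccc1)c1ccccc1.[I-] | intermediate
3 | ethyl 2-(triphenylphosphoranylidene)butanoate | CCOC(=O)C(CC)=P(c1ccccc1)(c1ccccc1)c1ccccc1 | intermediate
4 | propyltriphenylphosphonium bromide | CCC[P+](c1ccccc1)(c1ccccc1)c1ccccc1.[Br-] | starting material
5 | allyl chloroformate | C=CCOC(=O)Cl | starting material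
6 | triphenyl(propylidene)phosphorane | CCC=P(c1ccccc1)(c1ccccc1)c1ccccc1 | intermediate
7 | (1-oxo-1-(prop-2-en-1-yloxy)butan-2-yl)triphenylphosphonium chloride (racemic) | C=CCOC(=O)C(CC)[P+](c1ccccc1)(c1ccccc1)c1ccccc1.[Cl-] | intermediate
8 | prop-2-en-1-yl 2-(triphenylphosphoranylidene)butanoate | C=CCOC(=O)C(CC)=P(c1ccccc1)(c1ccccc1)c1ccccc1 | intermediate
9 | methyl 2-(hydroxymethyl)acrylate | C=C(CO)C(=O)OC | starting material
10 | methyl (S)-3-hydroxy-2-methylpropanoate | OC[C@H](C)C(=O)OC | intermediate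
11 | methyl (S)-3-((tert-butyldimethylsilyl)oxy)-2-methylpropanoate | CC(C)(C)[Si](C)(C)OC[C@H](C)C(=O)OC | intermediate
12 | tert-butyl acetate | CC(=O)OC(C)(C)C | starting material
13 | lithium 1-(tert-butoxy)ethen-1-olate (lithium enolate of 12) | [Li+].C=C([O-])OC(C)(C)C | intermediate
14 | tert-butyl (S)-5-((tert-butyldimethylsilyl)oxy)-4-methyl-3-oxopentanoate | CC(C)(C)[Si](C)(C)OC[C@H](C)C(=O)CC(=O)OC(C)(C)C | intermediate
15 | tert-butyl (3S,4S)-5-((tert-butyldimethylsilyl)oxy)-3-hydroxy-4-methylpentanoate | CC(C)(C)[Si](C)(C)OC[C@H](C)[C@@H](O)CC(=O)OC(C)(C)C | intermediate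
16 | dilithium alkoxide enolate of 15 | [Li+].[Li+].CC(C)(C)[Si](C)(C)OC[C@H](C)[C@@H]([O-])C=C([O-])OC(C)(C)C | intermediate
17 | tert-butyl (2R,3R,4S)-5-((tert-butyldimethylsilyl)oxy)-2-ethyl-3-hydroxy-4-methylpentanoate | CC(C)(C)[Si](C)(C)OC[C@H](C)[C@@H](O)[C@@H](CC)C(=O)OC(C)(C)C | intermediate
18 | tert-butyl (2R,3R,4S)-3,5-bis((tert-butyldimethylsilyl)oxy)-2-ethyl-4-methylpentanoate | CC(C)(C)[Si](C)(C)OC[C@H](C)[C@@H](O[Si](C)(C)C(C)(C)C)[C@@H](CC)C(=O)OC(C)(C)C | intermediate
19 | (2S,3R,4S)-3,5-bis((tert-butyldimethylsilyl)oxy)-2-ethyl-4-methylpentan-1-ol | CC(C)(C)[Si](C)(C)OC[C@H](C)[C@@H](O[Si](C)(C)C(C)(C)C)[C@@H](CC)CO | intermediate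
20 | (2R,3R,4S)-3,5-bis((tert-butyldimethylsilyl)oxy)-2-ethyl-4-methylpentanal | CC(C)(C)[Si](C)(C)OC[C@H](C)[C@@H](O[Si](C)(C)C(C)(C)C)[C@@H](CC)C=O | intermediate
21 | ethyl (2E,4S,5S,6S)-5,7-bis((tert-butyldimethylsilyl)oxy)-2,4-diethyl-6-methylhept-2-enoate | CC(C)(C)[Si](C)(C)OC[C@H](C)[C@@H](O[Si](C)(C)C(C)(C)C)[C@@H](CC)/C=C(\CC)C(=O)OCC | intermediate
22 | (2E,4S,5S,6S)-5,7-bis((tert-butyldimethylsilyl)oxy)-2,4-diethyl-6-methylhept-2-en-1-ol | CC(C)(C)[Si](C)(C)OC[C@H](C)[C@@H](O[Si](C)(C)C(C)(C)C)[C@@H](CC)/C=C(\CC)CO | intermediate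
23 | (2E,4S,5S,6S)-5,7-bis((tert-butyldimethylsilyl)oxy)-2,4-diethyl-6-methylhept-2-enal | CC(C)(C)[Si](C)(C)OC[C@H](C)[C@@H](O[Si](C)(C)C(C)(C)C)[C@@H](CC)/C=C(\CC)C=O | intermediate
24 | ethyl (2E,4E,6S,7S,8S)-7,9-bis((tert-butyldimethylsilyl)oxy)-2,4,6-triethyl-8-methylnona-2,4-dienoate | CC(C)(C)[Si](C)(C)OC[C@H](C)[C@@H](O[Si](C)(C)C(C)(C)C)[C@@H](CC)/C=C(\CC)/C=C(\CC)C(=O)OCC | intermediate
25 | (2E,4E,6S,7S,8S)-7,9-bis((tert-butyldimethylsilyl)oxy)-2,4,6-triethyl-8-methylnona-2,4-dien-1-ol | CC(C)(C)[Si](C)(C)OC[C@H](C)[C@@H](O[Si](C)(C)C(C)(C)C)[C@@H](CC)/C=C(\CC)/C=C(\CC)CO | intermediate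
26 | (2E,4E,6S,7S,8S)-7,9-bis((tert-butyldimethylsilyl)oxy)-2,4,6-triethyl-8-methylnona-2,4-dienal | CC(C)(C)[Si](C)(C)OC[C@H](C)[C@@H](O[Si](C)(C)C(C)(C)C)[C@@H](CC)/C=C(\CC)/C=C(\CC)C=O | intermediate
27 | diethyl benzylphosphonate | CCOP(=O)(Cc1ccccc1)OCC | starting material
28 | sodium salt of the benzylic carbanion of 27 | [Na+].CCOP(=O)([CH-]c1ccccc1)OCC | intermediate
29 | ((1E,3E,5E,7S,8S,9S)-8,10-bis((tert-butyldimethylsilyl)oxy)-3,5,7-triethyl-9-methyldeca-1,3,5-trien-1-yl)benzene | CC(C)(C)[Si](C)(C)OC[C@H](C)[C@@H](O[Si](C)(C)C(C)(C)C)[C@@H](CC)/C=C(\CC)/C=C(\CC)/C=C/c1ccccc1 | intermediate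
30 | (2S,3S,4S,5E,7E,9E)-3-((tert-butyldimethylsilyl)oxy)-4,6,8-triethyl-2-methyl-10-phenyldeca-5,7,9-trien-1-ol | OC[C@H](C)[C@@H](O[Si](C)(C)C(C)(C)C)[C@@H](CC)/C=C(\CC)/C=C(\CC)/C=C/c1ccccc1 | intermediate
31 | (2R,3S,4S,5E,7E,9E)-3-((tert-butyldimethylsilyl)oxy)-4,6,8-triethyl-2-methyl-10-phenyldeca-5,7,9-trienal | O=C[C@H](C)[C@@H](O[Si](C)(C)C(C)(C)C)[C@@H](CC)/C=C(\CC)/C=C(\CC)/C=C/c1ccccc1 | intermediate
32 | prop-2-en-1-yl (2E,4S,5R,6S,7E,9E,11E)-5-((tert-butyldimethylsilyl)oxy)-2,6,8,10-tetraethyl-4-methyl-12-phenyldodeca-2,7,9,11-tetraenoate | C=CCOC(=O)/C(CC)=C/[C@H](C)[C@@H](O[Si](C)(C)C(C)(C)C)[C@@H](CC)/C=C(\CC)/C=C(\CC)/C=C/c1ccccc1 | intermediate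
33 | prop-2-en-1-yl (1S,2R,3S,3aR,4R,5S,7aR)-2-((tert-butyldimethylsilyl)oxy)-1,4,5,7-tetraethyl-3-methyl-5-((E)-2-phenylethenyl)-2,3,3a,4,5,7a-hexahydro-1H-indene-4-carboxylate | CCC1=C[C@@](/C=C/c2ccccc2)(CC)[C@](CC)(C(=O)OCC=C)[C@@H]2[C@@H]1[C@H](CC)[C@H](O[Si](C)(C)C(C)(C)C)[C@H]2C | intermediate
34 | prop-2-en-1-yl (1S,2R,3S,3aR,4R,5S,7aR)-1,4,5,7-tetraethyl-2-hydroxy-3-methyl-5-((E)-2-phenylethenyl)-2,3,3a,4,5,7a-hexahydro-1H-indene-4-carboxylate | CCC1=C[C@@](/C=C/c2ccccc2)(CC)[C@](CC)(C(=O)OCC=C)[C@@H]2[C@@H]1[C@H](CC)[C@H](O)[C@H]2C | intermediate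
35 | prop-2-en-1-yl (1S,3S,3aR,4R,5S,7aR)-1,4,5,7-tetraethyl-3-methyl-2-oxo-5-((E)-2-phenylethenyl)-2,3,3a,4,5,7a-hexahydro-1H-indene-4-carboxylate | CCC1=C[C@@](/C=C/c2ccccc2)(CC)[C@](CC)(C(=O)OCC=C)[C@@H]2[C@@H]1[C@H](CC)C(=O)[C@H]2C | intermediate
36 | (1S,3S,3aR,4R,5S,7aR)-1,4,5,7-tetraethyl-3-methyl-2-oxo-5-((E)-2-phenylethenyl)-2,3,3a,4,5,7a-hexahydro-1H-indene-4-carboxylic acid | CCC1=C[C@@](/C=C/c2ccccc2)(CC)[C@](CC)(C(=O)O)[C@@H]2[C@@H]1[C@H](CC)C(=O)[C@H]2C | target

**Totals**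
Total step count: 23 (21 in the main line plus 2 ylide preparations).
Longest linear sequence: 21 steps (steps 3 to 23, from 9 to 36).

**Three steps most likely to fail, each with a fallback**

Step 20 (Wittig/intramolecular Diels-Alder) is the main risk, because two adjacent quaternary carbons form and the thermal reaction may be slow or less selective than expected. The fallback sets out from 31 and comes back at 33. Triphenyl(propylidene)phosphorane 6, generated from 4 with NaN(SiMe3)2 as in step 2, is formylated with ethyl formate (THF, 0 °C to rt) to 2-(triphenylphosphoranylidene)butanal F4. Wittig reaction of 31 with F4 (toluene, 80 °C) gives (2E,4S,5R,6S,7E,9E,11E)-5-((tert-butyldimethylsilyl)oxy)-2,6,8,10-tetraethyl-4-methyl-12-phenyldodeca-2,7,9,11-tetraenal F5. The enal is activated with Me2AlCl (CH2Cl2, -78 to -20 °C) for a Lewis-acid-promoted cycloaddition through the same endo transition state, giving (1S,2R,3S,3aR,4R,5S,7aR)-2-((tert-butyldimethylsilyl)oxy)-1,4,5,7-tetraethyl-3-methyl-5-((E)-2-phenylethenyl)-2,3,3a,4,5,7a-hexahydro-1H-indene-4-carbaldehyde F6. Pinnick oxidation (NaClO2, NaH2PO4, 2-methylbut-2-ene, t-BuOH/H2O) gives (1S,2R,3S,3aR,4R,5S,7aR)-2-((tert-butyldimethylsilyl)oxy)-1,4,5,7-tetraethyl-3-methyl-5-((E)-2-phenylethenyl)-2,3,3a,4,5,7a-hexahydro-1H-indene-4-carboxylic acid F7, and O-alkylation of its caesium salt (Cs2CO3, allyl bromide, DMF) gives 33.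

Step 7 (Fráter-Seebach ethylation) may stall because ethyl iodide is a slow electrophile towards the hindered dianion. The fallback sets out from 14 and comes back at 17. 14 is C-ethylated at the doubly activated C2 (K2CO3, EtI, acetone, 50 °C) to tert-butyl (4S)-5-((tert-butyldimethylsilyl)oxy)-2-ethyl-4-methyl-3-oxopentanoate F3, a mixture of C2 epimers that interconvert through the enol. A ketoreductase-mediated dynamic kinetic resolution (anti-selective enzyme from a panel, NADP+, i-PrOH, phosphate buffer pH 7, 30 °C) then reduces only the (2R) epimer to the (3R) alcohol, so the whole of F3 funnels to 17.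

Step 6 (ketoreductase reduction) may fail if no enzyme of the panel accepts the γ-branched, silylated substrate with the required facial sense. The fallback sets out from 11 and comes back at 15. 11 is half-reduced with i-Bu2AlH (CH2Cl2, -78 °C) to (S)-3-((tert-butyldimethylsilyl)oxy)-2-methylpropanal F1. 12 is converted with LiN(i-Pr)2 and TBSCl (THF, DMPU, -78 °C) into tert-butyl((1-(tert-butoxy)ethenyl)oxy)dimethylsilane F2. A BF3·OEt2-promoted Mukaiyama aldol addition of F2 to F1 (CH2Cl2, -78 °C) proceeds through the open Felkin-Anh transition state and gives the 3,4-syn ester 15 directly.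

**Further compounds**
F1 | step 6 | (S)-3-((tert-butyldimethylsilyl)oxy)-2-methylpropanal | CC(C)(C)[Si](C)(C)OC[C@H](C)C=O
F2 | step 6 | tert-butyl((1-(tert-butoxy)ethenyl)oxy)dimethylsilane | C=C(OC(C)(C)C)O[Si](C)(C)C(C)(C)C
F3 | step 7 | tert-butyl (4S)-5-((tert-butyldimethylsilyl)oxy)-2-ethyl-4-methyl-3-oxopentanoate (C2 epimers) | CC(C)(C)[Si](C)(C)OC[C@H](C)C(=O)C(CC)C(=O)OC(C)(C)C
F4 | step 20 | 2-(triphenylphosphoranylidene)butanal | CCC(C=O)=P(c1ccccc1)(c1ccccc1)c1ccccc1
F5 | step 20 | (2E,4S,5R,6S,7E,9E,11E)-5-((tert-butyldimethylsilyl)oxy)-2,6,8,10-tetraethyl-4-methyl-12-phenyldodeca-2,7,9,11-tetraenal | O=C/C(CC)=C/[C@H](C)[C@@H](O[Si](C)(C)C(C)(C)C)[C@@H](CC)/C=C(\CC)/C=C(\CC)/C=C/c1ccccc1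
F6 | step 20 | (1S,2R,3S,3aR,4R,5S,7aR)-2-((tert-butyldimethylsilyl)oxy)-1,4,5,7-tetraethyl-3-methyl-5-((E)-2-phenylethenyl)-2,3,3a,4,5,7a-hexahydro-1H-indene-4-carbaldehyde | CCC1=C[C@@](/C=C/c2ccccc2)(CC)[C@](CC)(C=O)[C@@H]2[C@@H]1[C@H](CC)[C@H](O[Si](C)(C)C(C)(C)C)[C@H]2C
F7 | step 20 | (1S,2R,3S,3aR,4R,5S,7aR)-2-((tert-butyldimethylsilyl)oxy)-1,4,5,7-tetraethyl-3-methyl-5-((E)-2-phenylethenyl)-2,3,3a,4,5,7a-hexahydro-1H-indene-4-carboxylic acid | CCC1=C[C@@](/C=C/c2ccccc2)(CC)[C@](CC)(C(=O)O)[C@@H]2[C@@H]1[C@H](CC)[C@H](O[Si](C)(C)C(C)(C)C)[C@H]2C
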